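Whatever a hand loses as substrate it must show as product, so in the south-west flask left-handed substrate and left-handed product together stay near half of the charge, and each hand's unreacted fraction follows from its product reading.

| setting | south-west | north | flask |
|---|---|---|---|
| left-handed substrate | 20 mM | 20 mM | 20 mM |
| right-handed substrate | 20 mM | 20 mM | 20 mM |
| partner | 3 equiv | 3 equiv | 3.00 equiv |
| protic impurity | 4 mM | 4 mM | 4.00 mM |
| free catalyst | 0.05 mol% | 0.075 mol% | 0.05 mol% |
| remark | the very flask that is asked about, followed so far | run made earlier |  |
| time |  |  | 4.0 d |

south-west run (percent of the left-handed substrate and right-handed substrate together charged)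

| time / h | left-handed product / % | right-handed product / % | left-handed substrate / % |
|---|---|---|---|
| 3.00 | 4 | 3 | 43 |
| 6.00 | 12 | 6 | 41 |
| 8.00 | 15 | 3 | 34 |
| 12.0 | 22 | 6 | 28 |
| 15.0 | 24 | 6 | 28 |
| 20.0 | 23 | 6 | 25 |

north run (percent of the left-handed substrate and right-handed substrate together charged)

| time / d | left-handed product / % | right-handed product / % | left-handed substrate / % |
|---|---|---|---|
| 0.333 | 19 | 8 | 33 |
| 0.500 | 23 | 3 | 26 |
| 0.833 | 27 | 6 | 22 |
| 1.04 | 25 | 8 | 24 |
| 1.67 | 26 | 7 | 24 |
| 2.50 | 29 | 8 | 23 |
| 4.00 | 27 | 5 | 27 |

(readings scatter by 1.5 percentage points)

* excess of left-handed product over right-handed product in the product at 5.0 h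
* excess of left-handed product over right-handed product in the product at 4.0 d
* part of the left-handed substrate and right-handed substrate charged together that has reacted at 4.0 d

- free catalyst is single-handed; left-handed substrate and right-handed substrate are mirror images of each other, charged as a racemate, each of them at the stated concentration
- an excess is the difference of the two amounts in percent of their sum
- an excess is below zero if the other one leads

From 12.0 h on, the south-west readings average 23.0% left-handed and 6.00% right-handed product, and I went to logarithms:

ln(left-handed fraction left) / ln(right-handed fraction left) = 4.82

This ratio, a reading averaged over the run so far and no constant, is what I carried as the apparent selectivity factor. The first three readings, centred near 5.67 h, average 10.3% and 4.00%, which gives a factor of 2.78, lower than the late reading, and an excess of 44.2%, my early estimate.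

I bracketed the conversion. From above stands the north run, with more catalyst, flat from 0.833 d to 4.00 d at 33.6%. From below stands the south-west reading at 12.0 h, 28.0%. The north flatness tightened my estimate to the south-west mean, 29.0%, with an excess of 58.6%.

The forecast says 46%, 59% and 30%, adding “No creep is expected”; its conversion lies inside the bracket, and its early excess stands above mine.

    free catalyst + right-handed substrate ⇌ catalyst intermediate B (K = 31.0 /M, k = 2.30 × 10⁶ /M/h)
    partner + catalyst intermediate B → free catalyst + right-handed product (k = 21000 /M/h)
    free catalyst + left-handed substrate ⇌ catalyst intermediate A (K = 380 /M, k = 87000 /M/h)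
    partner + protic impurity → quenched reagent (k = 37.0 /M/h)
    partner + catalyst intermediate A → free catalyst + left-handed product (k = 42000 /M/h)
    partner → decomposed reagent (k = 0.160 /h)
    2 free catalyst ⇌ resting dimer, settled at all times (K = 1.00 × 10⁷ /M)

The flask gives 49.4%, 61.9% and 28.5%, inside the bracket, and it stops with partner at 0% while 54% of its left-handed substrate remains; a tenfold time changes nothing. Applied to that remainder, the carried factor gives 6.00% right-handed product, and the flask holds 5.44%. The neighbour charged with 12.0 equiv of partner keeps 31% of its left-handed substrate, for which the same reckoning gives 10.7%, but that neighbour holds 21.4% right-handed product.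

Readings and results are calculated from invented constants, noise included.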